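**Plan**
1. Cuts: the C2=N bond of ring A is traced back to the N–H/C2–H pair of a piperidine. Both lactone C(=O)–O3 bonds are then cut, so rings A and B fall back on one monomer, methyl 8-[(2R,5S,6S)-5-hydroxy-6-methylpiperidin-2-yl]octanoate.
2. Enabling feature: each N-ring is a reduced 6-alkyl-2-methylpyridin-3-ol. N1, C2, its CH3 and C3 are the alanine skeleton, C6 with the seven-methylene ester chain is azelaic acid, and the unsubstituted C4–C5 pair is a two-carbon dienophile. This is the atom pattern of a 5-alkoxyoxazole cycloaddition.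
3. Forward: amide, then 5-ethoxyoxazole, then [4+2] addition of acrylic acid. This makes C3–C4 and C5–C6 and closes the six-membered ring, and loss of ethanol and CO2 gives the pyridinol.
4. Stereochemistry: one-face hydrogenation gives the all-cis C2/C3/C6 relationship, and a lipase kinetic resolution selects the (2S,3S,6R) series used for both rings.
5. Joining: the N-Cbz/O-TBS acid (future ring A) is esterified with the N-Boc alcohol (ring B). The methyl ester and silyl ether are then cleaved and the 26-membered dilactone is closed.
6. End game: Cbz removal, N-chlorination and loss of HCl towards C2 give the ring A imine, erasing only C2 of ring A. Boc removal then frees ring B.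

Key step: step 3

Remark on numbering: in each heterocycle N1, C2 (bears CH3), C3 (bears O), C6 (bears the chain). Ring A is the imine ring and ring B the piperidine ring. Racemates are written as both enantiomers joined by a dot.
Assumption: the lipase follows the usual medium/large-substituent rule for secondary alcohols, so the (3R)-alcohol is acetylated and the wanted (3S)-alcohol stays free.

**Step 1**
Reactants: 1 monomethyl azelate (9-methoxy-9-oxononanoic acid); 2 DL-alanine ethyl ester hydrochloride
Product: 4 methyl 9-[(1-ethoxy-1-oxopropan-2-yl)amino]-9-oxononanoate (racemic), via acid chloride 3 (not isolated)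
Conditions: SOCl2, cat. DMF, toluene, 50 °C, evaporate; then 2, Et3N, CH2Cl2, 0 °C to rt
Reagents that add atoms: none
Why: Acid chloride formation followed by N-acylation of a primary amine is routine, the methyl ester is inert, and the alanine stereocentre does not matter because step 2 flattens it.

**Step 2**
Reactants: 4 methyl 9-[(1-ethoxy-1-oxopropan-2-yl)amino]-9-oxononanoate
Product: 5 methyl 8-(5-ethoxy-4-methyl-1,3-oxazol-2-yl)octanoate
Conditions: P2O5, CHCl3, reflux; cold aq K2CO3 work-up
Reagents that add atoms: none
Why: In this Robinson–Gabriel-type cyclodehydration of an N-acyl α-amino ester the amide oxygen closes onto the activated ester carbonyl and water is lost, which is the standard entry to 2-substituted 5-ethoxy-4-methyloxazoles; the basic quench protects the acid-labile product.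

**Step 3**
Reactants: 5 methyl 8-(5-ethoxy-4-methyl-1,3-oxazol-2-yl)octanoate; 6 acrylic acid
Product: 9 methyl 8-(5-hydroxy-6-methylpyridin-2-yl)octanoate, via oxa-bridged cycloadduct 7 (not isolated), via ring-opened hemiketal 8 (not isolated)
Conditions: 6 (excess), hydroquinone (cat.), neat, 100 °C; aq NaHCO3 work-up
Reagents that add atoms: none
Why: The electron-rich oxazole 5 acts as a 2-azadiene (C2=N3–C4=C5) and adds acrylic acid across C2 and C5 in a concerted, normal-electron-demand [4π+2π] cycloaddition (Kondrat'eva pyridine synthesis), forming the C5–C6 and C3–C4 bonds of the later piperidine and giving the oxa-bridged adduct 7. The six-membered ring thus closes by an intermolecular cycloaddition that makes both bonds in one event rather than by a chain cyclisation, and the acidic medium then breaks the C6–O bridge bond with loss of a C5 proton to give hemiketal 8, whose oxygen stays on C3. In 8 the carboxyl sits on C4, β to the ethoxy leaving group on C3, so ethanol and CO2 leave in a decarboxylative elimination driven by aromatisation; the closest known cases are the reactions of 5-alkoxy-4-methyloxazoles with acrylic and maleic acid derivatives, in which a C4 carboxyl is the one that is lost. The selectivity needed is regiochemical: the carboxyl-bearing carbon must bond to oxazole C5, and this "ortho" orientation is secured by the 5-ethoxy donor, which places the largest HOMO coefficient on C2 so that C2 pairs with the β-carbon of acrylic acid. The stereocentres of 7 and 8 are transient and vanish on aromatisation, so no stereocontrol is required. Hydroquinone holds back polymerisation of the dienophile, and the remote methyl ester is a spectator.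

**Step 4**
Reactants: 9 methyl 8-(5-hydroxy-6-methylpyridin-2-yl)octanoate
Product: 10 rac-methyl 8-[(2R*,5S*,6S*)-5-hydroxy-6-methylpiperidin-2-yl]octanoate (all-cis)
Conditions: H2 (4 bar), PtO2, AcOH, rt; aq K2CO3 work-up
Reagents that add atoms: none
Why: In the heterogeneous hydrogenation of the protonated pyridine all hydrogens arrive from the catalyst-bound face, so the C2 methyl, C3 hydroxyl and C6 chain end up mutually cis (racemic), as is usual for 2,6-dialkylpyridin-3-ols.

**Step 5**
Reactants: 10 rac-methyl 8-[(2R*,5S*,6S*)-5-hydroxy-6-methylpiperidin-2-yl]octanoate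
Product: 11 rac-methyl 8-[(2R*,5S*,6S*)-1-(benzyloxycarbonyl)-5-hydroxy-6-methylpiperidin-2-yl]octanoate
Conditions: CbzCl, K2CO3, THF/H2O, 0 °C to rt
Reagents that add atoms: benzyl chloroformate, O=C(Cl)OCc1ccccc1
Why: Schotten–Baumann carbamoylation takes the amine in preference to the secondary alcohol and touches no stereocentre.

**Step 6**
Reactants: 11 rac-methyl 8-[(2R*,5S*,6S*)-1-(benzyloxycarbonyl)-5-hydroxy-6-methylpiperidin-2-yl]octanoate
Product: 12 methyl 8-[(2R,5S,6S)-1-(benzyloxycarbonyl)-5-hydroxy-6-methylpiperidin-2-yl]octanoate (single enantiomer)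
Conditions: Burkholderia cepacia lipase (immobilised), vinyl acetate, MTBE, 35 °C, stopped a little past half conversion; chromatography
Reagents that add atoms: none
Why: In this lipase-catalysed kinetic resolution by irreversible transesterification the enzyme should acetylate the carbinol whose large flank (C2 with CH3 and N) and medium flank (C4H2) correspond to (R), so the wanted (S)-carbinol stays free, and this selects the absolute configuration at C2, C3 and C6 of both rings.

**Step 7**
Reactants: 12 methyl 8-[(2R,5S,6S)-1-(benzyloxycarbonyl)-5-hydroxy-6-methylpiperidin-2-yl]octanoate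
Product: 14 methyl 8-[(2R,5S,6S)-1-(tert-butoxycarbonyl)-5-hydroxy-6-methylpiperidin-2-yl]octanoate, via free piperidine 13 (not isolated)
Conditions: H2 (1 atm), Pd/C, Boc2O, MeOH, rt, then 45 °C
Reagents that add atoms: di-tert-butyl dicarbonate, CC(C)(C)OC(=O)OC(=O)OC(C)(C)C
Why: In this one-pot carbamate exchange, hydrogenolysis of the benzyl carbamate frees amine 13 and Boc2O traps it; gentle warming makes up for the hindered nitrogen, and without DMAP the alcohol stays free.

**Step 8**
Reactants: 12 methyl 8-[(2R,5S,6S)-1-(benzyloxycarbonyl)-5-hydroxy-6-methylpiperidin-2-yl]octanoate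
Product: 15 methyl 8-[(2R,5S,6S)-1-(benzyloxycarbonyl)-5-(tert-butyldimethylsilyloxy)-6-methylpiperidin-2-yl]octanoate
Conditions: TBSOTf, 2,6-lutidine, CH2Cl2, 0 °C
Reagents that add atoms: tert-butyldimethylsilyl triflate, CC(C)(C)[Si](C)(C)OS(=O)(=O)C(F)(F)F
Why: Silyl triflate silylation handles hindered secondary alcohols, proceeds with retention at carbon, and is tolerated by the Cbz group and the ester.

**Step 9**
Reactants: 15 methyl 8-[(2R,5S,6S)-1-(benzyloxycarbonyl)-5-(tert-butyldimethylsilyloxy)-6-methylpiperidin-2-yl]octanoate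
Product: 16 8-[(2R,5S,6S)-1-(benzyloxycarbonyl)-5-(tert-butyldimethylsilyloxy)-6-methylpiperidin-2-yl]octanoic acid
Conditions: LiOH, THF/MeOH/H2O, rt; 1 M HCl to pH 3
Reagents that add atoms: lithium hydroxide, [Li+].[OH-]
Why: Saponification of an unhindered methyl ester leaves the carbamate and the TBS ether untouched under these conditions.

**Step 10**
Reactants: 16 8-[(2R,5S,6S)-1-(benzyloxycarbonyl)-5-(tert-butyldimethylsilyloxy)-6-methylpiperidin-2-yl]octanoic acid; 14 methyl 8-[(2R,5S,6S)-1-(tert-butoxycarbonyl)-5-hydroxy-6-methylpiperidin-2-yl]octanoate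
Product: 17 linear diester (ring A unit N-Cbz/O-TBS; ring B unit N-Boc/methyl ester)
Conditions: MNBA (2-methyl-6-nitrobenzoic anhydride), DMAP, Et3N, CH2Cl2, rt
Reagents that add atoms: none
Why: The Shiina esterification acylates the ring B oxygen with retention at C3, and allylic strain in the N-Boc piperidine pushes the C2/C6 groups axial and the hydroxyl equatorial, which makes it accessible.

**Step 11**
Reactants: 17 linear diester (ring A unit N-Cbz/O-TBS; ring B unit N-Boc/methyl ester)
Product: 18 linear ester acid (ring A unit N-Cbz/O-TBS; ring B unit N-Boc/free carboxylic acid)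
Conditions: Me3SnOH, ClCH2CH2Cl, 80 °C; 0.5 M HCl wash
Reagents that add atoms: trimethyltin hydroxide, C[Sn](C)(C)O
Why: Trimethyltin hydroxide hydrolysis favours the unhindered methyl ester over the internal ester of a flanked secondary ring alcohol, and keeping the ring A oxygen silylated at this stage rules out tin-promoted transesterification.

**Step 12**
Reactants: 18 linear ester acid (ring A unit N-Cbz/O-TBS; ring B unit N-Boc/free carboxylic acid)
Product: 19 seco acid (ring A unit N-Cbz/free C3–OH; ring B unit N-Boc/free carboxylic acid)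
Conditions: HF·pyridine, pyridine/THF, 0 °C to rt
Reagents that add atoms: none
Why: Fluoride-mediated desilylation buffered with pyridine cleaves the Si–O bond only and leaves the Boc group, the Cbz group and the ester intact.

**Step 13**
Reactants: 19 seco acid (ring A unit N-Cbz/free C3–OH; ring B unit N-Boc/free carboxylic acid)
Product: 20 26-membered dilactone (ring A N-Cbz; ring B N-Boc)
Conditions: MNBA, DMAP, CH2Cl2, high dilution, slow addition of 19, rt
Reagents that add atoms: none
Why: Shiina macrolactonisation under high dilution closes the large, nearly strain-free 26-membered ring through acyl–oxygen bond formation, so C3 of ring A keeps its configuration and both nitrogens are masked against lactam formation.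

**Step 14**
Reactants: 20 26-membered dilactone (ring A N-Cbz; ring B N-Boc)
Product: 21 26-membered dilactone (ring A N–H; ring B N-Boc)
Conditions: H2 (1 atm), Pd/C, EtOAc, rt
Reagents that add atoms: none
Why: Hydrogenolysis of the benzyl carbamate is orthogonal to the Boc group and the lactones and is done before any reducible C=N bond is present.

**Step 15**
Reactants: 21 26-membered dilactone (ring A N–H; ring B N-Boc)
Product: 23 N-Boc imine (ring A C2=N; ring B N-Boc), via N-chloroamine 22 (not isolated)
Conditions: NCS, CH2Cl2, 0 °C, dark; water wash; then DBU, toluene, rt to 50 °C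
Reagents that add atoms: none
Why: N-chlorination of the only N–H is followed by base-induced E2 dehydrochlorination of the N-chloroamine to the cyclic imine; in the ring A chair the axial N–Cl is antiperiplanar to both axial hydrogens at C2 and C6, but C2–H is acidified by the adjacent antiperiplanar C3–O(acyl) bond, so HCl should leave towards C2, erasing only that stereocentre and keeping C3 and C6.

**Step 16**
Reactants: 23 N-Boc imine (ring A C2=N; ring B N-Boc)
Product: 24 CNP0304114.1 (target)
Conditions: TFA/CH2Cl2 (1:4), 0 °C; cold aq NaHCO3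
Reagents that add atoms: none
Why: During acidolytic Boc cleavage the imine is merely protonated, and the low temperature, short contact time and cold mildly basic quench should keep C3 of ring A from epimerising through the enamine.

**Compound list**
1 | monomethyl azelate (9-methoxy-9-oxononanoic acid) | COC(=O)CCCCCCCC(=O)O | starting material
2 | DL-alanine ethyl ester hydrochloride | CCOC(=O)C(C)N.Cl | starting material
3 | methyl 9-chloro-9-oxononanoate | COC(=O)CCCCCCCC(=O)Cl | intermediate
4 | methyl 9-[(1-ethoxy-1-oxopropan-2-yl)amino]-9-oxononanoate (racemic, centre not specified) | CCOC(=O)C(C)NC(=O)CCCCCCCC(=O)OC | intermediate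
5 | methyl 8-(5-ethoxy-4-methyl-1,3-oxazol-2-yl)octanoate | CCOc1oc(CCCCCCCC(=O)OC)nc1C | intermediate
6 | acrylic acid | C=CC(=O)O | starting material
7 | 4-ethoxy-1-(8-methoxy-8-oxooctyl)-3-methyl-7-oxa-2-azabicyclo[2.2.1]hept-2-ene-5-carboxylic acid (transient, endo/exo mixture, racemic) | CCOC12OC(CCCCCCCC(=O)OC)(CC1C(=O)O)N=C2C | intermediate
8 | 3-ethoxy-3-hydroxy-6-(8-methoxy-8-oxooctyl)-2-methyl-3,4-dihydropyridine-4-carboxylic acid (transient, stereoisomer mixture) | CCOC1(O)C(C(=O)O)C=C(CCCCCCCC(=O)OC)N=C1C | intermediate
9 | methyl 8-(5-hydroxy-6-methylpyridin-2-yl)octanoate | Cc1nc(CCCCCCCC(=O)OC)ccc1O | intermediate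
10 | rac-methyl 8-[(2R*,5S*,6S*)-5-hydroxy-6-methylpiperidin-2-yl]octanoate, all-cis racemate | O[C@H]1CC[C@@H](CCCCCCCC(=O)OC)N[C@H]1C.O[C@@H]1CC[C@H](CCCCCCCC(=O)OC)N[C@@H]1C | intermediate
11 | rac-methyl 8-[(2R*,5S*,6S*)-1-(benzyloxycarbonyl)-5-hydroxy-6-methylpiperidin-2-yl]octanoate, all-cis racemate | O[C@H]1CC[C@@H](CCCCCCCC(=O)OC)N(C(=O)OCc2ccccc2)[C@H]1C.O[C@@H]1CC[C@H](CCCCCCCC(=O)OC)N(C(=O)OCc2ccccc2)[C@@H]1C | intermediate
12 | methyl 8-[(2R,5S,6S)-1-(benzyloxycarbonyl)-5-hydroxy-6-methylpiperidin-2-yl]octanoate | O[C@H]1CC[C@@H](CCCCCCCC(=O)OC)N(C(=O)OCc2ccccc2)[C@H]1C | intermediate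
13 | methyl 8-[(2R,5S,6S)-5-hydroxy-6-methylpiperidin-2-yl]octanoate | O[C@H]1CC[C@@H](CCCCCCCC(=O)OC)N[C@H]1C | intermediate
14 | methyl 8-[(2R,5S,6S)-1-(tert-butoxycarbonyl)-5-hydroxy-6-methylpiperidin-2-yl]octanoate | O[C@H]1CC[C@@H](CCCCCCCC(=O)OC)N(C(=O)OC(C)(C)C)[C@H]1C | intermediate
15 | methyl 8-[(2R,5S,6S)-1-(benzyloxycarbonyl)-5-(tert-butyldimethylsilyloxy)-6-methylpiperidin-2-yl]octanoate | CC(C)(C)[Si](C)(C)O[C@H]1CC[C@@H](CCCCCCCC(=O)OC)N(C(=O)OCc2ccccc2)[C@H]1C | intermediate
16 | 8-[(2R,5S,6S)-1-(benzyloxycarbonyl)-5-(tert-butyldimethylsilyloxy)-6-methylpiperidin-2-yl]octanoic acid | CC(C)(C)[Si](C)(C)O[C@H]1CC[C@@H](CCCCCCCC(=O)O)N(C(=O)OCc2ccccc2)[C@H]1C | intermediate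
17 | linear diester: acid 16 esterified with the C3 oxygen of 14 (N-Cbz, O-TBS, N-Boc, methyl ester) | CC(C)(C)[Si](C)(C)O[C@H]1CC[C@@H](CCCCCCCC(=O)O[C@H]2CC[C@@H](CCCCCCCC(=O)OC)N(C(=O)OC(C)(C)C)[C@H]2C)N(C(=O)OCc3ccccc3)[C@H]1C | intermediate
18 | linear ester acid: 17 with the terminal methyl ester cleaved | CC(C)(C)[Si](C)(C)O[C@H]1CC[C@@H](CCCCCCCC(=O)O[C@H]2CC[C@@H](CCCCCCCC(=O)O)N(C(=O)OC(C)(C)C)[C@H]2C)N(C(=O)OCc3ccccc3)[C@H]1C | intermediate
19 | seco acid: 18 with the ring A hydroxyl free | O[C@H]1CC[C@@H](CCCCCCCC(=O)O[C@H]2CC[C@@H](CCCCCCCC(=O)O)N(C(=O)OC(C)(C)C)[C@H]2C)N(C(=O)OCc3ccccc3)[C@H]1C | intermediate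
20 | 26-membered head-to-tail dilactone of the carpaine skeleton, ring A N-Cbz, ring B N-Boc, both rings (2S,3S,6R) | C[C@@H]1N(C(=O)OCc4ccccc4)[C@@H]2CCCCCCCC(=O)O[C@H]3CC[C@@H](CCCCCCCC(=O)O[C@H]1CC2)N(C(=O)OC(C)(C)C)[C@H]3C | intermediate
21 | the same dilactone, ring A N–H, ring B N-Boc | C[C@@H]1N[C@@H]2CCCCCCCC(=O)O[C@H]3CC[C@@H](CCCCCCCC(=O)O[C@H]1CC2)N(C(=O)OC(C)(C)C)[C@H]3C | intermediate
22 | the same dilactone, ring A N–Cl, ring B N-Boc | C[C@@H]1N(Cl)[C@@H]2CCCCCCCC(=O)O[C@H]3CC[C@@H](CCCCCCCC(=O)O[C@H]1CC2)N(C(=O)OC(C)(C)C)[C@H]3C | intermediate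
23 | dilactone with ring A as the 2-methyl-C2=N imine (3S,6R) and ring B N-Boc (2S,3S,6R) | CC1=N[C@@H]2CCCCCCCC(=O)O[C@H]3CC[C@@H](CCCCCCCC(=O)O[C@H]1CC2)N(C(=O)OC(C)(C)C)[C@H]3C | intermediate
24 | CNP0304114.1: dilactone with ring A imine (3S,6R) and ring B all-cis piperidine (2S,3S,6R) | CC1=N[C@@H]2CCCCCCCC(=O)O[C@H]3CC[C@@H](CCCCCCCC(=O)O[C@H]1CC2)N[C@H]3C | target

**Total step count:** 16
**Longest linear sequence:** 15 (steps 1–6 and 8–16; step 7 is the branch from 12)

**Steps most likely to fail**

Step 15. HCl may be lost with poor regiocontrol, towards C6 instead of C2, and prolonged contact with base may erode the configuration at C3. The fallback sets out from 21. It replaces the chloramine elimination by an N-oxidation whose direction is known to be steered to the carbon next to a ring C–O bond. Urea–H2O2 with catalytic Na2WO4 in MeOH (0 °C to rt) should take the ring A amine through the N-hydroxypiperidine F1 to the C2 ketonitrone F2. Deoxygenation of F2 with PPh3 under MoO2Cl2(dmf)2 catalysis in THF then comes back to the route at 23.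

Step 3. Aromatisation may run by proton loss instead of CO2 loss, and the addition may occur with the reversed orientation. The acid may also open the oxazole before it reacts, or the dienophile may polymerise. The fallback sets out from 5 and keeps the same cycloaddition, but with a symmetrical, non-acidic two-carbon partner. Ethylene under pressure (autoclave, toluene, about 170 °C) should give the oxa-bridged ethylene adduct F3. This opens to the ring-opened hemiketal F4, which only has to lose ethanol, and the sequence comes back at 9. Regiochemistry and decarboxylation then no longer matter, and unactivated cis-alkenes are known partners of 5-ethoxy-4-methyloxazoles at such temperatures.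

Step 6. The enzyme may discriminate the enantiomers poorly at a hindered ring alcohol, and acyl transfer from the chain methyl ester may compete. The fallback sets out from 11 and replaces the enzymatic step by a physical separation: preparative supercritical-fluid chromatography on a polysaccharide chiral stationary phase, with the absolute configuration assigned on a crystalline derivative. It comes back at 12, and no compound outside the list is made (F0).

**Further compounds**
F1 | step 15 | dilactone with ring A N–OH and ring B N-Boc | C[C@@H]1N(O)[C@@H]2CCCCCCCC(=O)O[C@H]3CC[C@@H](CCCCCCCC(=O)O[C@H]1CC2)N(C(=O)OC(C)(C)C)[C@H]3C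
F2 | step 15 | dilactone with ring A as the C2 ketonitrone and ring B N-Boc | CC1=[N+]([O-])[C@@H]2CCCCCCCC(=O)O[C@H]3CC[C@@H](CCCCCCCC(=O)O[C@H]1CC2)N(C(=O)OC(C)(C)C)[C@H]3C
F3 | step 3 | methyl 8-(4-ethoxy-3-methyl-7-oxa-2-azabicyclo[2.2.1]hept-2-en-1-yl)octanoate (transient, racemic) | CCOC12OC(CCCCCCCC(=O)OC)(CC1)N=C2C
F4 | step 3 | methyl 8-(5-ethoxy-5-hydroxy-6-methyl-4,5-dihydropyridin-2-yl)octanoate (transient, racemic) | CCOC1(O)CC=C(CCCCCCCC(=O)OC)N=C1C
F0 | step 6 | none | none
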